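(The earlier runs and the new flask were generated by integration with constants of no real substance; noise was put on by code.)

Substrate falls at 0.127 s⁻¹ in Saturday's run, read between its first two points, which is a lifetime of 7.85 s. Friday's run, with half the free catalyst, reads 0.0695 s⁻¹, so the rate follows c(free catalyst).

| setting | Saturday's | Friday's | Monday's | midnight | winter | summer |
|---|---|---|---|---|---|---|
| substrate | 0.061 M | 0.061 M | 0.061 M | 0.061 M | 0.061 M | 0.061 M (fed, over 2.0 min) |
| reagent | 1.2 equiv | 1.2 equiv | 1.2 equiv | 1.20 equiv (fed, over 2.0 min) | 1.20 equiv | 1.20 equiv |
| capture agent | 0.0183 M | 0.0183 M | 0.0183 M | 0.0183 M | 0.0183 M | 0.0183 M |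
| free catalyst | 2 mol% | 1 mol% | 1.5 mol% | 2 mol% | 2 mol% | 2 mol% |
| second catalyst | 0.2 mol% | 0.2 mol% | 0.2 mol% | 0.2 mol% | 0.2 mol% | 0.2 mol% |
| remark | run made earlier | run made earlier | run made earlier | all else is in the flask from the start; the feed brings no volume worth counting | everything together at the start | all else is in the flask from the start; the feed brings no volume worth counting |
| time |  |  |  | 2.5 min | 2.5 min | 2.5 min |

Saturday's run (percent of the substrate charged)

| time / min | target / % | substrate / % |
|---|---|---|
| 0.200 | 10.5 | 21.0 |
| 0.417 | 23.6 | 4.0 |
| 0.667 | 34.7 | 0 |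
| 1.33 | 47.8 | 0.5 |
| 2.50 | 51.8 | 0.2 |

Friday's run (percent of the substrate charged)

| time / s | target / % | substrate / % |
|---|---|---|
| 20.0 | 15.1 | 26.1 |
| 40.0 | 27.9 | 6.5 |
| 50.0 | 32.8 | 2.8 |
| 80.0 | 41.8 | 1.1 |
| 90.0 | 43.4 | 0 |

Monday's run (percent of the substrate charged)

| time / s | target / % | substrate / % |
|---|---|---|
| 10.0 | 8.3 | 40.7 |
| 25.0 | 21.5 | 7.8 |
| 40.0 | 30.6 | 1.9 |
| 60.0 | 41.0 | 0 |
| 90.0 | 46.6 | 0.4 |

(scatter of a reading: 1 percentage point)



- the flask that comes out highest in amount of target, in percent of the substrate charged, or "all alike" when all lie within 1.5 percentage points (midnight / winter / summer / all alike)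
- target at the end, in percent of the substrate charged, midnight
- target at the end, in percent of the substrate charged, winter
- target at the end, in percent of the substrate charged, summer

The quantity to carry is the standing share, the substrate lifetime divided by the feed time: 6.54 %. Winter has Saturday's recipe, so its substrate is reckoned to leave at the reading of 0.127 s⁻¹ of what stands. In summer, with the same 2 mol% of free catalyst, the feed supplies 0.00833 s⁻¹ of the charge, slower by a factor of 15.2, so once feed and loss balance, the standing substrate in summer is reckoned at that share of the charge. After summer's feed stops, 30.0 s of decay remain, reckoned to lower the standing substrate by a factor of 45.6, to 0.143 % of the charge at the asked time.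

Saturday's last reading has 48.0 % of the charge as neither target nor substrate. If that loss needs substrate beside what substrate becomes, summer's small share lowers it, and this reckoning puts summer above winter, which repeats Saturday near 51.8 %. Midnight reverses the picture: within one substrate lifetime, 6.54 % of its reagent has arrived while its substrate was charged whole at the start, so if target needs reagent, that same loss grows, and this reckoning puts midnight below winter.

The forecast gave midnight 47 %, winter 52 % and summer 46 %, with winter highest: “Winter is my best guess, though mechanism uncertainty is real.”

Summer comes out highest at 60.6 %, with winter at 52.5 % and midnight at 39.8 %. At the end, side product stands at 17.9 % in summer, 35.5 % in winter and 40.2 % in midnight.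

    reagent + catalyst intermediate → second catalyst + target (k = 129 L mol⁻¹ s⁻¹)
    second catalyst + open intermediate ⇌ catalyst intermediate (K = 68.0 L mol⁻¹, k = 6540 L mol⁻¹ s⁻¹)
    substrate + open intermediate → side product (k = 1.36 L mol⁻¹ s⁻¹)
    substrate + free catalyst → free catalyst + open intermediate (k = 82.2 L mol⁻¹ s⁻¹)
    open intermediate + capture agent → trapped intermediate (k = 0.460 L mol⁻¹ s⁻¹)

Against the standing share of 6.54 %, summer holds 7.32 % of substrate at 2.00 min. For the neighbour of summer with 0.024 M of substrate and the loadings held, the lifetime is reckoned to stretch by a factor of 2.54, the share to become 16.6 %, and decay after the feed to bring it to 3.70 %. That neighbour holds 4.01 % of substrate at 2.50 min.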